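The 6-linked genistein unit is cut across its pyranone at O1–C8a and C4–C4a. Ring A of that unit carries O1 and C4 on the adjacent carbons C8a and C4a, with the C5 oxygen next to C4a. A C4a–C8a aryne polarised by the C5 methoxy group can therefore take up 4-methoxyphenylacetic acid by C–O insertion, placing the oxygen on C8a and the acyl carbon on C4a in one operation. The precursor is an ortho-silyl aryl triflate already joined through its C6 to C8 of tri-O-methylgenistein. Its biaryl bond comes from Suzuki coupling of a boronate made by lithiation between the two methoxy groups, where electrophilic halogenation of the silylphenol would be unreliable.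

Key step: step 9

Remark: the target is drawn without a configuration at the hindered 6,8'-biaryl axis, so no atroposelective control is planned and the axially chiral compounds from 11 onward are taken as racemates. Locants C4a, C5, C8a and so on refer to the chromen-4-one numbering of the 6-linked unit of the target.

Step 1
Reactants: 1 3,5-dimethoxyphenol
Product: 2 2-bromo-3,5-dimethoxyphenol
Conditions: NBS (1.0 equiv), CH2Cl2, −78 °C to rt; chromatography to remove the minor 4-bromo isomer
Reagents that add atoms: N-bromosuccinimide O=C1CCC(=O)N1Br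
Why: Electrophilic aromatic bromination, in which the hydroxyl group directs NBS to the two equivalent ortho carbons (each also para to a methoxy group) while the more crowded carbon between the two methoxy groups reacts more slowly at low temperature.

Step 2
Reactants: 2 2-bromo-3,5-dimethoxyphenol
Product: 5 [3,5-dimethoxy-2-(trimethylsilyl)phenoxy]triisopropylsilane, via bromoaryl trimethylsilyl ether 3 (not isolated), via lithium 2-silylphenoxide 4 (not isolated)
Conditions: HMDS, THF, 70 °C; evaporate; n-BuLi, THF, −78 °C; TIPSOTf, −78 °C to rt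
Reagents that add atoms: hexamethyldisilazane C[Si](C)(C)N[Si](C)(C)C; triisopropylsilyl trifluoromethanesulfonate CC(C)[Si](OS(=O)(=O)C(F)(F)F)(C(C)C)C(C)C
Why: O-Silylation followed by bromine–lithium exchange triggers the retro-Brook (1,3 oxygen-to-carbon) silyl shift that places trimethylsilyl on the former C–Br carbon, and the lithium phenoxide is capped in the same flask as a bulky triisopropylsilyl ether that does not direct metalation.

Step 3
Reactants: 5 [3,5-dimethoxy-2-(trimethylsilyl)phenoxy]triisopropylsilane
Product: 7 2-[2,6-dimethoxy-4-(triisopropylsilyloxy)-3-(trimethylsilyl)phenyl]-4,4,5,5-tetramethyl-1,3,2-dioxaborolane, via aryllithium 6 (not isolated)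
Conditions: n-BuLi, TMEDA, THF, 0 °C; 2-isopropoxy-4,4,5,5-tetramethyl-1,3,2-dioxaborolane, −78 °C to rt; aq NH4Cl
Reagents that add atoms: 2-isopropoxy-4,4,5,5-tetramethyl-1,3,2-dioxaborolane CC(C)OB1OC(C)(C)C(C)(C)O1
Why: Directed ortho-metalation followed by borylation, in which the hydrogen between the two methoxy groups is the most acidic in the ring and the triisopropylsilyloxy group shields the only other ring hydrogen, so the aryllithium should form at the inter-methoxy carbon and be trapped by the borate ester.

Step 4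
Reactants: 8 genistein
Product: 9 5,7-dimethoxy-3-(4-methoxyphenyl)chromen-4-one (tri-O-methylgenistein)
Conditions: MeI (excess), K2CO3, DMF, 50 °C
Reagents that add atoms: iodomethane CI
Why: Williamson ether synthesis, with excess iodomethane and warming so that the hydrogen-bonded 5-hydroxyl is alkylated as well as the 7- and 4'-hydroxyls.

Step 5
Reactants: 9 5,7-dimethoxy-3-(4-methoxyphenyl)chromen-4-one
Product: 10 8-iodo-5,7-dimethoxy-3-(4-methoxyphenyl)chromen-4-one
Conditions: NIS (1.05 equiv), TFA (cat.), MeCN, rt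
Reagents that add atoms: N-iodosuccinimide O=C1CCC(=O)N1I
Why: Electrophilic aromatic iodination, which in 5,7-dimethoxylated chromen-4-ones is expected at C8 (ortho to O1 and the 7-methoxy group, para to the 5-methoxy group) in preference to the more crowded C6 and to the less activated anisyl ring.

Step 6
Reactants: 7 2-[2,6-dimethoxy-4-(triisopropylsilyloxy)-3-(trimethylsilyl)phenyl]-4,4,5,5-tetramethyl-1,3,2-dioxaborolane; 10 8-iodo-5,7-dimethoxy-3-(4-methoxyphenyl)chromen-4-one
Product: 11 8-[2,6-dimethoxy-4-(triisopropylsilyloxy)-3-(trimethylsilyl)phenyl]-5,7-dimethoxy-3-(4-methoxyphenyl)chromen-4-one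
Conditions: Pd(OAc)2 (5 mol %), SPhos (10 mol %), K3PO4, toluene/H2O (10:1), 90 °C
Reagents that add atoms: none
Why: Suzuki–Miyaura coupling, in which the dialkylbiarylphosphine SPhos is suited to tetra-ortho-substituted biaryls and the electron-rich boronate is paired with an aryl iodide that undergoes oxidative addition readily.

Step 7
Reactants: 11 8-[2,6-dimethoxy-4-(triisopropylsilyloxy)-3-(trimethylsilyl)phenyl]-5,7-dimethoxy-3-(4-methoxyphenyl)chromen-4-one
Product: 12 8-[4-hydroxy-2,6-dimethoxy-3-(trimethylsilyl)phenyl]-5,7-dimethoxy-3-(4-methoxyphenyl)chromen-4-one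
Conditions: TBAF (1.1 equiv), AcOH (1.1 equiv), THF, 0 °C
Reagents that add atoms: none
Why: Fluoride-mediated silyl ether cleavage, in which the oxygen–silicon bond with its phenoxide leaving group should break far faster than the aryl carbon–silicon bond, while acetic acid keeps the medium from becoming strongly basic.

Step 8
Reactants: 12 8-[4-hydroxy-2,6-dimethoxy-3-(trimethylsilyl)phenyl]-5,7-dimethoxy-3-(4-methoxyphenyl)chromen-4-one
Product: 13 8-[2,6-dimethoxy-4-(trifluoromethanesulfonyloxy)-3-(trimethylsilyl)phenyl]-5,7-dimethoxy-3-(4-methoxyphenyl)chromen-4-one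
Conditions: PhNTf2 (1.2 equiv), DBU, MeCN, rt to 40 °C
Reagents that add atoms: N-phenylbis(trifluoromethanesulfonimide) O=S(=O)(N(c1ccccc1)S(=O)(=O)C(F)(F)F)C(F)(F)F
Why: O-Sulfonylation of the phenoxide with the mild triflyl donor PhNTf2, which works on phenols flanked by a silyl group and leaves the chromenone carbonyl alone where triflic anhydride might activate it.

Step 9
Reactants: 13 8-[2,6-dimethoxy-4-(trifluoromethanesulfonyloxy)-3-(trimethylsilyl)phenyl]-5,7-dimethoxy-3-(4-methoxyphenyl)chromen-4-one; 14 4-methoxyphenylacetic acid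
Product: 16 8-{4-hydroxy-2,6-dimethoxy-3-[2-(4-methoxyphenyl)acetyl]phenyl}-5,7-dimethoxy-3-(4-methoxyphenyl)chromen-4-one, via aryne 15 (not isolated)
Conditions: 14 (1.5 equiv), CsF (4 equiv), THF, 125 °C, sealed tube
Reagents that add atoms: none
Why: Fluoride attacks the trimethylsilyl group of 13 and the neighbouring triflate departs, giving aryne 15 with its strained bond across C4a–C8a; the carboxylate of 14 adds through oxygen to C8a, the aryl anion left at C4a attacks the ester carbonyl in a 4-exo-trig closure, and the strained four-membered alkoxide opens to the C8a phenoxide and the C4a ketone. The closest known reaction type is the fluoride-induced insertion of arynes into the C–O bond of carboxylic acids to give ortho-hydroxyaryl ketones, formally the result of an anionic ortho-Fries shift of the aryl ester. No ring is kept in the product (the four-membered ring is transient) and no stereocentre is formed. The step needs oxygen at C8a and the acyl carbon at C4a, and the C5 methoxy group secures this, because it distorts the aryne so that the nucleophile attacks the remote, less hindered C8a and the negative charge develops at C4a beside the inductively withdrawing oxygen. A modest excess of the acid keeps the carboxylate, not the product phenoxide or an enolate, as the main trap for the aryne, and the high temperature should favour acyl transfer over protonation of the aryl anion.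

Step 10
Reactants: 16 8-{4-hydroxy-2,6-dimethoxy-3-[2-(4-methoxyphenyl)acetyl]phenyl}-5,7-dimethoxy-3-(4-methoxyphenyl)chromen-4-one
Product: 18 5,5',7,7'-tetramethoxy-3,3'-bis(4-methoxyphenyl)-6,8'-bichromene-4,4'-dione, via enaminone 17 (not isolated)
Conditions: DMF dimethyl acetal (3 equiv), toluene, 90 °C
Reagents that add atoms: N,N-dimethylformamide dimethyl acetal COC(OC)N(C)C
Why: Condensation of the activated methylene with DMF dimethyl acetal gives the enaminone, and the only free hydroxyl (on C8a) adds to its β-carbon in a 6-endo-trig closure and expels dimethylamine, the standard deoxybenzoin route to isoflavones.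

Step 11
Reactants: 18 5,5',7,7'-tetramethoxy-3,3'-bis(4-methoxyphenyl)-6,8'-bichromene-4,4'-dione
Product: 19 5,5',7,7'-tetrahydroxy-3,3'-bis(4-hydroxyphenyl)-6,8'-bichromene-4,4'-dione (target)
Conditions: BBr3 (excess), CH2Cl2, −78 °C to rt; then MeOH, H2O
Reagents that add atoms: none
Why: Lewis-acid ether cleavage, in which BBr3 coordinates each methoxy oxygen and bromide removes the methyl group by SN2, a standard global demethylation of polymethoxylated flavonoids that the acid-stable chromenone rings should tolerate.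

Compound list
1 | 3,5-dimethoxyphenol | COc1cc(O)cc(OC)c1 | starting material
2 | 2-bromo-3,5-dimethoxyphenol | Oc1cc(OC)cc(OC)c1Br | intermediate
3 | (2-bromo-3,5-dimethoxyphenoxy)trimethylsilane | C[Si](C)(C)Oc1cc(OC)cc(OC)c1Br | intermediate (not isolated)
4 | lithium 3,5-dimethoxy-2-(trimethylsilyl)phenoxide | [Li+].[O-]c1cc(OC)cc(OC)c1[Si](C)(C)C | intermediate (not isolated)
5 | [3,5-dimethoxy-2-(trimethylsilyl)phenoxy]triisopropylsilane | COc1cc(OC)c([Si](C)(C)C)c(O[Si](C(C)C)(C(C)C)C(C)C)c1 | intermediate
6 | [2,6-dimethoxy-4-(triisopropylsilyloxy)-3-(trimethylsilyl)phenyl]lithium | [Li]c1c(OC)cc(O[Si](C(C)C)(C(C)C)C(C)C)c([Si](C)(C)C)c1OC | intermediate (not isolated)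
7 | 2-[2,6-dimethoxy-4-(triisopropylsilyloxy)-3-(trimethylsilyl)phenyl]-4,4,5,5-tetramethyl-1,3,2-dioxaborolane | COc1cc(O[Si](C(C)C)(C(C)C)C(C)C)c([Si](C)(C)C)c(OC)c1B1OC(C)(C)C(C)(C)O1 | intermediate
8 | genistein, 5,7-dihydroxy-3-(4-hydroxyphenyl)chromen-4-one | O=c1c(-c2ccc(O)cc2)coc2cc(O)cc(O)c12 | starting material
9 | 5,7-dimethoxy-3-(4-methoxyphenyl)chromen-4-one | COc1ccc(cc1)-c1coc2cc(OC)cc(OC)c2c1=O | intermediate
10 | 8-iodo-5,7-dimethoxy-3-(4-methoxyphenyl)chromen-4-one | COc1ccc(cc1)-c1coc2c(I)c(OC)cc(OC)c2c1=O | intermediate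
11 | 8-[2,6-dimethoxy-4-(triisopropylsilyloxy)-3-(trimethylsilyl)phenyl]-5,7-dimethoxy-3-(4-methoxyphenyl)chromen-4-one | COc1ccc(cc1)-c1coc2c(-c3c(OC)cc(O[Si](C(C)C)(C(C)C)C(C)C)c([Si](C)(C)C)c3OC)c(OC)cc(OC)c2c1=O | intermediate
12 | 8-[4-hydroxy-2,6-dimethoxy-3-(trimethylsilyl)phenyl]-5,7-dimethoxy-3-(4-methoxyphenyl)chromen-4-one | COc1ccc(cc1)-c1coc2c(-c3c(OC)cc(O)c([Si](C)(C)C)c3OC)c(OC)cc(OC)c2c1=O | intermediate
13 | 8-[2,6-dimethoxy-4-(trifluoromethanesulfonyloxy)-3-(trimethylsilyl)phenyl]-5,7-dimethoxy-3-(4-methoxyphenyl)chromen-4-one | COc1ccc(cc1)-c1coc2c(-c3c(OC)cc(OS(=O)(=O)C(F)(F)F)c([Si](C)(C)C)c3OC)c(OC)cc(OC)c2c1=O | intermediate (key-step precursor)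
14 | 4-methoxyphenylacetic acid | COc1ccc(CC(=O)O)cc1 | starting material
15 | 8-(3,4-didehydro-2,6-dimethoxyphenyl)-5,7-dimethoxy-3-(4-methoxyphenyl)chromen-4-one (aryne; triple bond between the former C–Si and C–OTf carbons) | COC1=C(C(OC)=CC#C1)c1c(OC)cc(OC)c2c1occ(-c1ccc(OC)cc1)c2=O | intermediate (not isolated)
16 | 8-{4-hydroxy-2,6-dimethoxy-3-[2-(4-methoxyphenyl)acetyl]phenyl}-5,7-dimethoxy-3-(4-methoxyphenyl)chromen-4-one | COc1ccc(cc1)-c1coc2c(-c3c(OC)cc(O)c(C(=O)Cc4ccc(OC)cc4)c3OC)c(OC)cc(OC)c2c1=O | intermediate (key-step product)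
17 | 8-{3-[3-(dimethylamino)-2-(4-methoxyphenyl)prop-2-enoyl]-4-hydroxy-2,6-dimethoxyphenyl}-5,7-dimethoxy-3-(4-methoxyphenyl)chromen-4-one (alkene geometry not assigned; lost on ring closure) | COc1ccc(cc1)-c1coc2c(-c3c(OC)cc(O)c(C(=O)C(=CN(C)C)c4ccc(OC)cc4)c3OC)c(OC)cc(OC)c2c1=O | intermediate (not isolated)
18 | 5,5',7,7'-tetramethoxy-3,3'-bis(4-methoxyphenyl)-6,8'-bichromene-4,4'-dione | COc1ccc(cc1)-c1coc2c(-c3c(OC)cc4occ(-c5ccc(OC)cc5)c(=O)c4c3OC)c(OC)cc(OC)c2c1=O | intermediate
19 | 5,5',7,7'-tetrahydroxy-3,3'-bis(4-hydroxyphenyl)-6,8'-bichromene-4,4'-dione | O=c1c(-c2ccc(O)cc2)coc2cc(O)c(-c3c(O)cc(O)c4c(=O)c(-c5ccc(O)cc5)coc34)c(O)c12 | target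

Total step count: 11. Longest linear sequence: 9 steps (steps 1, 2, 3, 6, 7, 8, 9, 10 and 11 from 3,5-dimethoxyphenol); steps 4 and 5 are the two-step branch from genistein.

Steps most likely to fail

Step 9. The aryl anion may be protonated before it reaches the ester carbonyl, so that an aryl ester builds up in place of the ketone, or the aryne may be consumed by the product phenoxide. Fallback: setting out from 12, protodesilylation with trifluoroacetic acid in CH2Cl2 at rt would give 8-(4-hydroxy-2,6-dimethoxyphenyl)-5,7-dimethoxy-3-(4-methoxyphenyl)chromen-4-one F1, a phenol whose two positions ortho to the hydroxyl are equivalent. Friedel–Crafts acylation of F1 with 14 in BF3·OEt2 at 70 °C, the classical deoxybenzoin synthesis from phloroglucinol-type phenols, would then place the acyl group beside the free hydroxyl and come back to the route at 16.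

Step 6. Protodeboronation of the doubly ortho-oxygenated boronate may outrun transmetalation at the crowded palladium centre. Fallback: setting out from 5, lithiation as in step 3 gives 6, which with ZnCl2 in THF would be converted into chloro[2,6-dimethoxy-4-(triisopropylsilyloxy)-3-(trimethylsilyl)phenyl]zinc F2. Negishi coupling of F2 with 10 (Pd2(dba)3, RuPhos, THF, 65 °C), which runs without base or water, would come back to the route at 11.

Step 3. Deprotonation may be slow, or may stray to the hydrogen beside the silyloxy group or to a silicon-bound methyl group. Fallback: setting out from 1, the position is fixed by halogens instead.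
- Silylation (TIPSCl, imidazole, DMF) would give (3,5-dimethoxyphenoxy)triisopropylsilane F3.
- Lithiation of this symmetric ether between its methoxy groups (n-BuLi, THF, 0 °C) would give [2,6-dimethoxy-4-(triisopropylsilyloxy)phenyl]lithium F4, and 1,2-dibromotetrachloroethane would convert it into (4-bromo-3,5-dimethoxyphenoxy)triisopropylsilane F5.
- Iodination with NIS at one of the two equivalent remaining positions would give (4-bromo-2-iodo-3,5-dimethoxyphenoxy)triisopropylsilane F6.
- Iodine–lithium exchange (n-BuLi, one equivalent, THF, −100 °C), much faster than bromine–lithium exchange, would give [3-bromo-2,4-dimethoxy-6-(triisopropylsilyloxy)phenyl]lithium F7, and TMSCl would silylate it to [4-bromo-3,5-dimethoxy-2-(trimethylsilyl)phenoxy]triisopropylsilane F8.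
- Bromine–lithium exchange on F8 (n-BuLi, THF, −78 °C) would then give aryllithium 6 at a position fixed by the halogen, and borylation as in step 3 would come back to the route at 7.

Further compounds
F1 | step 9 | 8-(4-hydroxy-2,6-dimethoxyphenyl)-5,7-dimethoxy-3-(4-methoxyphenyl)chromen-4-one | COc1ccc(cc1)-c1coc2c(-c3c(OC)cc(O)cc3OC)c(OC)cc(OC)c2c1=O
F2 | step 6 | chloro[2,6-dimethoxy-4-(triisopropylsilyloxy)-3-(trimethylsilyl)phenyl]zinc | COc1cc(O[Si](C(C)C)(C(C)C)C(C)C)c([Si](C)(C)C)c(OC)c1[Zn]Cl
F3 | step 3 | (3,5-dimethoxyphenoxy)triisopropylsilane | COc1cc(OC)cc(O[Si](C(C)C)(C(C)C)C(C)C)c1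
F4 | step 3 | [2,6-dimethoxy-4-(triisopropylsilyloxy)phenyl]lithium | [Li]c1c(OC)cc(O[Si](C(C)C)(C(C)C)C(C)C)cc1OC
F5 | step 3 | (4-bromo-3,5-dimethoxyphenoxy)triisopropylsilane | COc1cc(O[Si](C(C)C)(C(C)C)C(C)C)cc(OC)c1Br
F6 | step 3 | (4-bromo-2-iodo-3,5-dimethoxyphenoxy)triisopropylsilane | COc1cc(O[Si](C(C)C)(C(C)C)C(C)C)c(I)c(OC)c1Br
F7 | step 3 | [3-bromo-2,4-dimethoxy-6-(triisopropylsilyloxy)phenyl]lithium | [Li]c1c(OC)c(Br)c(OC)cc1O[Si](C(C)C)(C(C)C)C(C)C
F8 | step 3 | [4-bromo-3,5-dimethoxy-2-(trimethylsilyl)phenoxy]triisopropylsilane | COc1cc(O[Si](C(C)C)(C(C)C)C(C)C)c([Si](C)(C)C)c(OC)c1Br
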